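**Retrosynthetic overview**

- Feature: C3 of pyranone ring C of unit 1 (the 5-hydroxy-7-methoxyflavone half, rings A, C, B) is bonded to C6'' of the trioxygenated benzo ring D of unit 2 (the luteolin half, rings D, E, F) and sits next to C2, which carries ring B. This is the 3-aryl pattern an isoflavone acquires by aryl migration.
- Ring E is cut last at O1''–C2'' and C4''–C4a'': oxa-Michael addition of a ring D para-phenol to methyl 3-[3,4-bis(benzyloxy)phenyl]prop-2-ynoate, then Friedel–Crafts closure.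
- Ring C is cut at C3–C6'' and O1–C2 together: oxidative 1,2-shift of ring D from C-beta to C-alpha of a beta,beta-diaryl enone with Tl(NO3)3 in methanol, then acid closure by the ring A oxygen.
- The enone comes from the ring A ynone (salicylaldehyde MOM ether plus 4-benzyloxyphenylacetylide, then oxidation) by conjugate addition of the ring D cuprate; C6'' is fixed as the metalated carbon by a TIPS-directed bromination.
- Ring order: ring C (step 7), then ring E (step 13); rings A, B, D and F come from the starting materials.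

Key step: step 7

Assumptions:
- 3,5-Bis(benzyloxy)phenol, 2-hydroxy-4,6-dimethoxybenzaldehyde, 1-(benzyloxy)-4-ethynylbenzene and 3,4-bis(benzyloxy)benzaldehyde are taken as commercial.
- The enone precursor of the key step is drawn as the 2Z isomer. Cuprate additions to ynones pass through an allenolate and can give both alkene isomers; either is carried on, because the key step destroys the alkene geometry.
- The target SMILES defines no configuration for the hindered C3–C6'' axis. The route gives the racemate if that axis is configurationally stable.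

**Route**

Step 1
Reactants: 1 3,5-bis(benzyloxy)phenol
Product: 2 [3,5-bis(benzyloxy)phenoxy]tri(propan-2-yl)silane
Conditions: TIPSCl, imidazole, DMF, rt
Reagents that add atoms: chlorotri(propan-2-yl)silane, CC(C)[Si](Cl)(C(C)C)C(C)C
Why: Imidazole-promoted O-silylation of the phenol; the bulky TIPS ether is chosen to shield both carbons ortho to this oxygen in step 2 and to outlast the acid of step 7.

Step 2
Reactants: 2 [3,5-bis(benzyloxy)phenoxy]tri(propan-2-yl)silane
Product: 3 [3,5-bis(benzyloxy)-4-bromophenoxy]tri(propan-2-yl)silane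
Conditions: NBS (1.0 equiv), CH2Cl2, −78 °C to 0 °C
Reagents that add atoms: N-bromosuccinimide, O=C1CCC(=O)N1Br
Why: Electrophilic aromatic bromination should go to the carbon between the two benzyloxy groups (para to the silyloxy group) because the two other activated sites are flanked by the bulky TIPS ether, which fixes the future C6'' as the metalated carbon.

Step 3
Reactants: 4 2-hydroxy-4,6-dimethoxybenzaldehyde
Product: 5 2,4-dimethoxy-6-(methoxymethoxy)benzaldehyde
Conditions: NaH, DMF, 0 °C; MOMCl, 0 °C to rt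
Reagents that add atoms: chloromethyl methyl ether, COCCl
Why: Williamson O-alkylation of the sodium phenoxide gives the MOM ether, which masks the future O1 (a free hydroxyl would close onto the beta,beta-diaryl enone as a 2,2-diarylchromanone and would be oxidised by trivalent thallium) and is released by the acid of step 7.

Step 4
Reactants: 6 1-(benzyloxy)-4-ethynylbenzene; 5 2,4-dimethoxy-6-(methoxymethoxy)benzaldehyde
Product: 8 rac-3-[4-(benzyloxy)phenyl]-1-[2,4-dimethoxy-6-(methoxymethoxy)phenyl]prop-2-yn-1-ol, via lithium arylacetylide 7 (not isolated)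
Conditions: 6, n-BuLi, THF, −78 °C; then 5, −78 °C to 0 °C; aq NH4Cl
Reagents that add atoms: none
Why: 1,2-Addition of a lithium acetylide to the aldehyde; the new carbinol centre is racemic and is removed by the oxidation in step 5.

Step 5
Reactants: 8 rac-3-[4-(benzyloxy)phenyl]-1-[2,4-dimethoxy-6-(methoxymethoxy)phenyl]prop-2-yn-1-ol
Product: 9 3-[4-(benzyloxy)phenyl]-1-[2,4-dimethoxy-6-(methoxymethoxy)phenyl]prop-2-yn-1-one
Conditions: activated MnO2 (excess), CH2Cl2, rt
Reagents that add atoms: none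
Why: MnO2 oxidation of a doubly activated (benzylic and propargylic) alcohol to the ynone, leaving the MOM and benzyl ethers untouched.

Step 6
Reactants: 3 [3,5-bis(benzyloxy)-4-bromophenoxy]tri(propan-2-yl)silane; 9 3-[4-(benzyloxy)phenyl]-1-[2,4-dimethoxy-6-(methoxymethoxy)phenyl]prop-2-yn-1-one
Product: 12 (2Z)-3-[2,6-bis(benzyloxy)-4-{[tri(propan-2-yl)silyl]oxy}phenyl]-3-[4-(benzyloxy)phenyl]-1-[2,4-dimethoxy-6-(methoxymethoxy)phenyl]prop-2-en-1-one, via aryllithium 10 (not isolated), via lithium diarylcuprate 11 (not isolated)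
Conditions: 3 (2.2 equiv), t-BuLi (4.4 equiv), THF, −78 °C; CuBr·SMe2 (1.1 equiv), −78 °C to −40 °C; then 9, −78 °C to −20 °C; aq NH4Cl/NH3
Reagents that add atoms: none
Why: Conjugate addition of a Gilman diarylcuprate to an ynone forms the C-beta–C6'' bond at an unhindered sp carbon, and 2,6-dialkoxyphenyl cuprates are known to transfer their aryl group in 1,4-additions; the alkene geometry is of no consequence for step 7.

Step 7
Reactants: 12 (2Z)-3-[2,6-bis(benzyloxy)-4-{[tri(propan-2-yl)silyl]oxy}phenyl]-3-[4-(benzyloxy)phenyl]-1-[2,4-dimethoxy-6-(methoxymethoxy)phenyl]prop-2-en-1-one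
Product: 14 3-[2,6-bis(benzyloxy)-4-{[tri(propan-2-yl)silyl]oxy}phenyl]-2-[4-(benzyloxy)phenyl]-5,7-dimethoxychromen-4-one, via beta-keto dimethyl ketal 13 (not isolated)
Conditions: Tl(NO3)3·3H2O (1.2 equiv), MeOH–HC(OMe)3, rt; then aq HCl (3 M), MeOH–THF, 50 °C
Reagents that add atoms: none
Why: Proposed new method: trivalent thallium should add to C-alpha of the enone while methanol traps the diaryl-stabilised C-beta cation; ring D then shifts from C-beta to C-alpha through a phenonium bridge as monovalent thallium departs (forming C3–C6''), and methanol captures the resulting oxocarbenium to give the racemic ketal 13. The closest known reaction is the Tl(NO3)3 rearrangement of 2'-oxygenated chalcones to 1,2-diaryl-3,3-dimethoxypropan-1-ones on the way to isoflavones, which has not been applied to a beta,beta-diaryl enone. The acid then removes the MOM group and ionises the ketal, and the ring A hydroxyl attacks the C2 oxocarbenium in a 6-exo-trig closure (O1–C2), after which loss of methanol gives ring C. No stereocentre remains, since the C-alpha centre of 13 becomes sp2. The step needs ring D to migrate in preference to ring B: ring D is the more electron-rich aryl, its departure relieves crowding at the di-ortho-substituted quaternary carbon, and the ring B left behind has a para-alkoxy group that stabilises the C2 cation. The aryl TIPS ether is expected to survive both stages, and any desilylated material is simply compound 15.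

Step 8
Reactants: 14 3-[2,6-bis(benzyloxy)-4-{[tri(propan-2-yl)silyl]oxy}phenyl]-2-[4-(benzyloxy)phenyl]-5,7-dimethoxychromen-4-one
Product: 15 3-[2,6-bis(benzyloxy)-4-hydroxyphenyl]-2-[4-(benzyloxy)phenyl]-5,7-dimethoxychromen-4-one
Conditions: TBAF, AcOH, THF, 0 °C to rt
Reagents that add atoms: none
Why: Fluoride cleavage of the aryl silyl ether, buffered with acetic acid so that the phenoxide is protonated at once and the chromone is not exposed to base.

Step 9
Reactants: 16 3,4-bis(benzyloxy)benzaldehyde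
Product: 17 1,2-bis(benzyloxy)-4-(2,2-dibromoethenyl)benzene
Conditions: CBr4, PPh3, CH2Cl2, 0 °C
Reagents that add atoms: carbon tetrabromide, BrC(Br)(Br)Br
Why: First stage of the Corey–Fuchs reaction, a Wittig-type dibromo-olefination of the aldehyde.

Step 10
Reactants: 17 1,2-bis(benzyloxy)-4-(2,2-dibromoethenyl)benzene
Product: 19 methyl 3-[3,4-bis(benzyloxy)phenyl]prop-2-ynoate, via lithium arylacetylide 18 (not isolated)
Conditions: n-BuLi (2.1 equiv), THF, −78 °C; ClCO2Me, −78 °C to 0 °C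
Reagents that add atoms: methyl chloroformate, COC(=O)Cl
Why: Second stage of the Corey–Fuchs reaction: elimination and Br–Li exchange give the lithium acetylide, which is C-acylated by the chloroformate.

Step 11
Reactants: 15 3-[2,6-bis(benzyloxy)-4-hydroxyphenyl]-2-[4-(benzyloxy)phenyl]-5,7-dimethoxychromen-4-one; 19 methyl 3-[3,4-bis(benzyloxy)phenyl]prop-2-ynoate
Product: 20 methyl (2Z)-3-[3,4-bis(benzyloxy)phenyl]-3-(3,5-bis(benzyloxy)-4-{2-[4-(benzyloxy)phenyl]-5,7-dimethoxy-4-oxochromen-3-yl}phenoxy)prop-2-enoate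
Conditions: K2CO3, DMF, 80 °C
Reagents that add atoms: none
Why: Base-mediated oxa-Michael addition of the phenoxide to the aryl propiolate (first stage of the Ruhemann flavone synthesis) forms O1''–C2''; anti addition should give the Z enoate, and the other isomer is equally usable because the geometry equilibrates under the acid of step 13.

Step 12
Reactants: 20 methyl (2Z)-3-[3,4-bis(benzyloxy)phenyl]-3-(3,5-bis(benzyloxy)-4-{2-[4-(benzyloxy)phenyl]-5,7-dimethoxy-4-oxochromen-3-yl}phenoxy)prop-2-enoate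
Product: 21 (2Z)-3-[3,4-bis(benzyloxy)phenyl]-3-(3,5-bis(benzyloxy)-4-{2-[4-(benzyloxy)phenyl]-5,7-dimethoxy-4-oxochromen-3-yl}phenoxy)prop-2-enoic acid
Conditions: LiOH·H2O, THF–MeOH–H2O, 40 °C; then 1 M HCl to pH 3
Reagents that add atoms: lithium hydroxide, [Li+].[OH-]
Why: Saponification of the methyl ester under mild conditions that should leave the vinylogous carbonate and the hindered 2,3-diarylchromone intact.

Step 13
Reactants: 21 (2Z)-3-[3,4-bis(benzyloxy)phenyl]-3-(3,5-bis(benzyloxy)-4-{2-[4-(benzyloxy)phenyl]-5,7-dimethoxy-4-oxochromen-3-yl}phenoxy)prop-2-enoic acid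
Product: 23 3-{5,7-bis(benzyloxy)-2-[3,4-bis(benzyloxy)phenyl]-4-oxochromen-6-yl}-2-[4-(benzyloxy)phenyl]-5,7-dimethoxychromen-4-one, via mixed trifluoroacetic anhydride 22 (not isolated)
Conditions: TFAA, CH2Cl2, 0 °C to rt
Reagents that add atoms: none
Why: Intramolecular Friedel–Crafts acylation through the mixed anhydride closes ring E (C4''–C4a'') at a ring D carbon that is ortho and para to benzyloxy groups; the two candidate carbons are constitutionally equivalent, so only the 6''-linked flavone can form.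

Step 14
Reactants: 23 3-{5,7-bis(benzyloxy)-2-[3,4-bis(benzyloxy)phenyl]-4-oxochromen-6-yl}-2-[4-(benzyloxy)phenyl]-5,7-dimethoxychromen-4-one
Product: 24 3-[2-(3,4-dihydroxyphenyl)-5,7-dihydroxy-4-oxochromen-6-yl]-5-hydroxy-2-(4-hydroxyphenyl)-7-methoxychromen-4-one
Conditions: BCl3, pentamethylbenzene, CH2Cl2, −78 °C to rt; MeOH, then aqueous work-up
Reagents that add atoms: none
Why: Lewis-acid ether cleavage: BCl3 with pentamethylbenzene as benzyl cation scavenger removes the five benzyl ethers and, through a boron chelate with the C4 carbonyl, the peri 5-methoxy group, while the unchelated 7-methoxy group is not attacked by BCl3 at these temperatures.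

**Compound list**

1 | 3,5-bis(benzyloxy)phenol | Oc1cc(OCc2ccccc2)cc(OCc2ccccc2)c1 | starting material
2 | [3,5-bis(benzyloxy)phenoxy]tri(propan-2-yl)silane | CC(C)[Si](Oc1cc(OCc2ccccc2)cc(OCc2ccccc2)c1)(C(C)C)C(C)C | intermediate
3 | [3,5-bis(benzyloxy)-4-bromophenoxy]tri(propan-2-yl)silane | CC(C)[Si](Oc1cc(OCc2ccccc2)c(Br)c(OCc2ccccc2)c1)(C(C)C)C(C)C | intermediate
4 | 2-hydroxy-4,6-dimethoxybenzaldehyde | COc1cc(O)c(C=O)c(OC)c1 | starting material
5 | 2,4-dimethoxy-6-(methoxymethoxy)benzaldehyde | COCOc1cc(OC)cc(OC)c1C=O | intermediate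
6 | 1-(benzyloxy)-4-ethynylbenzene | C#Cc1ccc(OCc2ccccc2)cc1 | starting material
7 | lithium [4-(benzyloxy)phenyl]ethynide | [Li]C#Cc1ccc(OCc2ccccc2)cc1 | intermediate
8 | rac-3-[4-(benzyloxy)phenyl]-1-[2,4-dimethoxy-6-(methoxymethoxy)phenyl]prop-2-yn-1-ol | COCOc1cc(OC)cc(OC)c1C(O)C#Cc1ccc(OCc2ccccc2)cc1 | intermediate
9 | 3-[4-(benzyloxy)phenyl]-1-[2,4-dimethoxy-6-(methoxymethoxy)phenyl]prop-2-yn-1-one | COCOc1cc(OC)cc(OC)c1C(=O)C#Cc1ccc(OCc2ccccc2)cc1 | intermediate
10 | [2,6-bis(benzyloxy)-4-{[tri(propan-2-yl)silyl]oxy}phenyl]lithium | [Li]c1c(OCc2ccccc2)cc(O[Si](C(C)C)(C(C)C)C(C)C)cc1OCc1ccccc1 | intermediate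
11 | lithium bis[2,6-bis(benzyloxy)-4-{[tri(propan-2-yl)silyl]oxy}phenyl]cuprate (monovalent copper) | [Li+].CC(C)[Si](Oc1cc(OCc2ccccc2)c([Cu-]c2c(OCc3ccccc3)cc(O[Si](C(C)C)(C(C)C)C(C)C)cc2OCc2ccccc2)c(OCc2ccccc2)c1)(C(C)C)C(C)C | intermediate
12 | (2Z)-3-[2,6-bis(benzyloxy)-4-{[tri(propan-2-yl)silyl]oxy}phenyl]-3-[4-(benzyloxy)phenyl]-1-[2,4-dimethoxy-6-(methoxymethoxy)phenyl]prop-2-en-1-one | COCOc1cc(OC)cc(OC)c1C(=O)/C=C(/c1ccc(OCc2ccccc2)cc1)c1c(OCc2ccccc2)cc(O[Si](C(C)C)(C(C)C)C(C)C)cc1OCc1ccccc1 | intermediate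
13 | rac-2-[2,6-bis(benzyloxy)-4-{[tri(propan-2-yl)silyl]oxy}phenyl]-3-[4-(benzyloxy)phenyl]-1-[2,4-dimethoxy-6-(methoxymethoxy)phenyl]-3,3-dimethoxypropan-1-one | COCOc1cc(OC)cc(OC)c1C(=O)C(c1c(OCc2ccccc2)cc(O[Si](C(C)C)(C(C)C)C(C)C)cc1OCc1ccccc1)C(OC)(OC)c1ccc(OCc2ccccc2)cc1 | intermediate
14 | 3-[2,6-bis(benzyloxy)-4-{[tri(propan-2-yl)silyl]oxy}phenyl]-2-[4-(benzyloxy)phenyl]-5,7-dimethoxychromen-4-one | COc1cc(OC)c2c(=O)c(-c3c(OCc4ccccc4)cc(O[Si](C(C)C)(C(C)C)C(C)C)cc3OCc3ccccc3)c(-c3ccc(OCc4ccccc4)cc3)oc2c1 | intermediate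
15 | 3-[2,6-bis(benzyloxy)-4-hydroxyphenyl]-2-[4-(benzyloxy)phenyl]-5,7-dimethoxychromen-4-one | COc1cc(OC)c2c(=O)c(-c3c(OCc4ccccc4)cc(O)cc3OCc3ccccc3)c(-c3ccc(OCc4ccccc4)cc3)oc2c1 | intermediate
16 | 3,4-bis(benzyloxy)benzaldehyde | O=Cc1ccc(OCc2ccccc2)c(OCc2ccccc2)c1 | starting material
17 | 1,2-bis(benzyloxy)-4-(2,2-dibromoethenyl)benzene | BrC(Br)=Cc1ccc(OCc2ccccc2)c(OCc2ccccc2)c1 | intermediate
18 | lithium [3,4-bis(benzyloxy)phenyl]ethynide | [Li]C#Cc1ccc(OCc2ccccc2)c(OCc2ccccc2)c1 | intermediate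
19 | methyl 3-[3,4-bis(benzyloxy)phenyl]prop-2-ynoate | COC(=O)C#Cc1ccc(OCc2ccccc2)c(OCc2ccccc2)c1 | intermediate
20 | methyl (2Z)-3-[3,4-bis(benzyloxy)phenyl]-3-(3,5-bis(benzyloxy)-4-{2-[4-(benzyloxy)phenyl]-5,7-dimethoxy-4-oxochromen-3-yl}phenoxy)prop-2-enoate | COC(=O)/C=C(\Oc1cc(OCc2ccccc2)c(-c2c(-c3ccc(OCc4ccccc4)cc3)oc3cc(OC)cc(OC)c3c2=O)c(OCc2ccccc2)c1)c1ccc(OCc2ccccc2)c(OCc2ccccc2)c1 | intermediate
21 | (2Z)-3-[3,4-bis(benzyloxy)phenyl]-3-(3,5-bis(benzyloxy)-4-{2-[4-(benzyloxy)phenyl]-5,7-dimethoxy-4-oxochromen-3-yl}phenoxy)prop-2-enoic acid | OC(=O)/C=C(\Oc1cc(OCc2ccccc2)c(-c2c(-c3ccc(OCc4ccccc4)cc3)oc3cc(OC)cc(OC)c3c2=O)c(OCc2ccccc2)c1)c1ccc(OCc2ccccc2)c(OCc2ccccc2)c1 | intermediate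
22 | (2Z)-3-[3,4-bis(benzyloxy)phenyl]-3-(3,5-bis(benzyloxy)-4-{2-[4-(benzyloxy)phenyl]-5,7-dimethoxy-4-oxochromen-3-yl}phenoxy)prop-2-enoic trifluoroacetic anhydride | O=C(OC(=O)C(F)(F)F)/C=C(\Oc1cc(OCc2ccccc2)c(-c2c(-c3ccc(OCc4ccccc4)cc3)oc3cc(OC)cc(OC)c3c2=O)c(OCc2ccccc2)c1)c1ccc(OCc2ccccc2)c(OCc2ccccc2)c1 | intermediate
23 | 3-{5,7-bis(benzyloxy)-2-[3,4-bis(benzyloxy)phenyl]-4-oxochromen-6-yl}-2-[4-(benzyloxy)phenyl]-5,7-dimethoxychromen-4-one | COc1cc(OC)c2c(=O)c(-c3c(OCc4ccccc4)cc4oc(-c5ccc(OCc6ccccc6)c(OCc6ccccc6)c5)cc(=O)c4c3OCc3ccccc3)c(-c3ccc(OCc4ccccc4)cc3)oc2c1 | intermediate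
24 | 3-[2-(3,4-dihydroxyphenyl)-5,7-dihydroxy-4-oxochromen-6-yl]-5-hydroxy-2-(4-hydroxyphenyl)-7-methoxychromen-4-one | COc1cc(O)c2c(=O)c(-c3c(O)cc4oc(-c5ccc(O)c(O)c5)cc(=O)c4c3O)c(-c3ccc(O)cc3)oc2c1 | target

**Step count and risks**

Total step count: 14. Longest linear sequence: 10 steps (steps 3, 4, 5, 6, 7, 8, 11, 12, 13, 14, from aldehyde 4).

Steps most likely to fail:

1. Step 7 (proposed new method). The aryl shift may not take the intended course: ring B may migrate in place of ring D, oxythallation of the crowded trisubstituted alkene may be slow, or trivalent thallium may oxidise or thallate the electron-rich rings before rearrangement. The fallback uses known chemistry; it sets out from ynone 9 and bromide 3 and comes back at compound 14. Acidic methanol (HCl, MeOH, 60 °C) removes the MOM group of 9 and the freed phenol closes 6-endo-dig onto the ynone to give 2-[4-(benzyloxy)phenyl]-5,7-dimethoxychromen-4-one F1. C3 lithiation with LDA in THF at −78 °C and an I2 quench gives 2-[4-(benzyloxy)phenyl]-3-iodo-5,7-dimethoxychromen-4-one F2. Bromide 3 is converted by t-BuLi and then 2-isopropoxy-4,4,5,5-tetramethyl-1,3,2-dioxaborolane into 2-[2,6-bis(benzyloxy)-4-{[tri(propan-2-yl)silyl]oxy}phenyl]-4,4,5,5-tetramethyl-1,3,2-dioxaborolane F3. Suzuki–Miyaura coupling of F2 with F3 (Pd(OAc)2, SPhos, K3PO4, toluene–H2O, 100 °C) forms the C3–C6'' bond directly and gives 14, which continues at step 8.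

2. Step 6. Transfer of the di-ortho-substituted aryl group from copper may be sluggish, and 1,2-addition to the carbonyl or decomposition of the cuprate on warming may compete. The fallback sets out from ynone 9 and bromide 3 and comes back at compound 12. Anti hydroiodination of 9 (LiI, AcOH, MeCN, rt) gives (2Z)-3-[4-(benzyloxy)phenyl]-1-[2,4-dimethoxy-6-(methoxymethoxy)phenyl]-3-iodoprop-2-en-1-one F4. Bromide 3 is converted by t-BuLi and then ZnCl2 into [2,6-bis(benzyloxy)-4-{[tri(propan-2-yl)silyl]oxy}phenyl]zinc chloride F5. Negishi coupling of F4 with F5 (Pd(OAc)2, SPhos, THF, 50 °C) replaces iodine with retention of the alkene geometry and gives 12.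

3. Step 11. The ambident phloroglucinol-type phenoxide may attack through carbon instead of oxygen, and addition to the electron-rich aryl ynoate may be slow or reversible at the temperature needed. The fallback sets out from phenol 15 and comes back at compound 23, bypassing steps 12 and 13 as well. Ortho C-acetylation of 15 (Ac2O, BF3·OEt2, CH2Cl2, rt, through the aryl acetate and a Fries shift) gives 3-[3-acetyl-2,6-bis(benzyloxy)-4-hydroxyphenyl]-2-[4-(benzyloxy)phenyl]-5,7-dimethoxychromen-4-one F6. Claisen–Schmidt condensation of F6 with aldehyde 16 (KOH, EtOH, rt) gives (2E)-3-[3,4-bis(benzyloxy)phenyl]-1-(2,4-bis(benzyloxy)-3-{2-[4-(benzyloxy)phenyl]-5,7-dimethoxy-4-oxochromen-3-yl}-6-hydroxyphenyl)prop-2-en-1-one F7. Oxidative cyclisation of the 2'-hydroxychalcone (catalytic I2, DMSO, 120 °C) closes and dehydrogenates ring E to give 23.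

Further compounds
F1 | step 7 | 2-[4-(benzyloxy)phenyl]-5,7-dimethoxychromen-4-one | COc1cc(OC)c2c(=O)cc(-c3ccc(OCc4ccccc4)cc3)oc2c1
F2 | step 7 | 2-[4-(benzyloxy)phenyl]-3-iodo-5,7-dimethoxychromen-4-one | COc1cc(OC)c2c(=O)c(I)c(-c3ccc(OCc4ccccc4)cc3)oc2c1
F3 | step 7 | 2-[2,6-bis(benzyloxy)-4-{[tri(propan-2-yl)silyl]oxy}phenyl]-4,4,5,5-tetramethyl-1,3,2-dioxaborolane | CC(C)[Si](Oc1cc(OCc2ccccc2)c(B2OC(C)(C)C(C)(C)O2)c(OCc2ccccc2)c1)(C(C)C)C(C)C
F4 | step 6 | (2Z)-3-[4-(benzyloxy)phenyl]-1-[2,4-dimethoxy-6-(methoxymethoxy)phenyl]-3-iodoprop-2-en-1-one | COCOc1cc(OC)cc(OC)c1C(=O)/C=C(\I)c1ccc(OCc2ccccc2)cc1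
F5 | step 6 | [2,6-bis(benzyloxy)-4-{[tri(propan-2-yl)silyl]oxy}phenyl]zinc chloride | Cl[Zn]c1c(OCc2ccccc2)cc(O[Si](C(C)C)(C(C)C)C(C)C)cc1OCc1ccccc1
F6 | step 11 | 3-[3-acetyl-2,6-bis(benzyloxy)-4-hydroxyphenyl]-2-[4-(benzyloxy)phenyl]-5,7-dimethoxychromen-4-one | COc1cc(OC)c2c(=O)c(-c3c(OCc4ccccc4)cc(O)c(C(C)=O)c3OCc3ccccc3)c(-c3ccc(OCc4ccccc4)cc3)oc2c1
F7 | step 11 | (2E)-3-[3,4-bis(benzyloxy)phenyl]-1-(2,4-bis(benzyloxy)-3-{2-[4-(benzyloxy)phenyl]-5,7-dimethoxy-4-oxochromen-3-yl}-6-hydroxyphenyl)prop-2-en-1-one | COc1cc(OC)c2c(=O)c(-c3c(OCc4ccccc4)cc(O)c(C(=O)/C=C/c4ccc(OCc5ccccc5)c(OCc5ccccc5)c4)c3OCc3ccccc3)c(-c3ccc(OCc4ccccc4)cc3)oc2c1
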